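**Retrosynthetic overview**
1. Target ⇒ saturate the CH2–CH2 linker (diimide) after a Wittig union of bicyclic phosphonium salt 11 with peroxy aldehyde-acid 22.
2. 11 ⇐ silyl ether 10 ⇐ acyclic 5-hydroxyfarnesyl ether 7, by a chiral-acid, allyl-cation bicyclisation that closes rings A and B and sets both ring-fusion centres in one operation.
3. 7 ⇐ citral + the allylbarium reagent from prenol-derived chloride 4.
4. 22 ⇐ glycol cleavage of 21 ⇐ epoxy β-lactone 19 + H2O2 (epoxide perhydrolysis, then the hydroperoxide opens the β-lactone: 1,2-dioxane closed with inversion at both C–O carbons); 19 ⇐ Sharpless epoxide of geraniol + propanoyl chloride.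
5. Ring order: rings A and B together (step 5), 1,2-dioxane (step 11), fragments joined last (steps 13–14).

Assumption: citral is used as its commercial E/Z mixture and 7 as the racemic carbinol (both elements are erased in the allyl cation of step 5); the catalyst antipode in step 5 and the quinine-series catalyst in step 10 are taken in the sense that gives the drawn configurations, to be confirmed on the first run.

**Step 1**
Reactants: 1 3-methylbut-2-en-1-ol (prenol)
Product: 2 tert-butyl(dimethyl)[(3-methylbut-2-en-1-yl)oxy]silane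
Conditions: TBSCl, imidazole, CH2Cl2, 0 °C to rt
Reagents that add atoms: tert-butyldimethylsilyl chloride, CC(C)(C)[Si](C)(C)Cl
Why: Silyl ether protection of the primary allylic alcohol so that it survives the organobarium and acid steps; no stereocentre is involved.

**Step 2**
Reactants: 2 tert-butyl(dimethyl)[(3-methylbut-2-en-1-yl)oxy]silane
Product: 3 (2E)-4-{[tert-butyl(dimethyl)silyl]oxy}-2-methylbut-2-en-1-ol
Conditions: SeO2 (10 mol%), t-BuOOH, salicylic acid (cat.), CH2Cl2, rt
Reagents that add atoms: tert-butyl hydroperoxide, CC(C)(C)OO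
Why: Riley allylic oxidation (ene reaction then [2,3]-sigmatropic shift) attacks the methyl group trans to the chain of a trisubstituted alkene, so the E-allylic alcohol forms selectively.

**Step 3**
Reactants: 3 (2E)-4-{[tert-butyl(dimethyl)silyl]oxy}-2-methylbut-2-en-1-ol
Product: 4 tert-butyl{[(2E)-4-chloro-3-methylbut-2-en-1-yl]oxy}dimethylsilane
Conditions: NCS, Me2S, CH2Cl2, −20 to 0 °C
Reagents that add atoms: N-chlorosuccinimide, O=C1CCC(=O)N1Cl
Why: Corey–Kim chlorination replaces the allylic hydroxyl by chloride through SN2 attack on the alkoxysulfonium salt, without allylic transposition and with the E-alkene and silyl ether intact.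

**Step 4**
Reactants: 4 tert-butyl{[(2E)-4-chloro-3-methylbut-2-en-1-yl]oxy}dimethylsilane; 5 citral (3,7-dimethylocta-2,6-dienal, E/Z mixture)
Product: 7 (2E)-1-{[tert-butyl(dimethyl)silyl]oxy}-3,7,11-trimethyldodeca-2,6,10-trien-5-ol (6E/6Z mixture, racemic carbinol), via allylbarium chloride 6 (not isolated)
Conditions: BaI2, lithium biphenylide (LiC12H10, 2 equiv), THF, rt; 4, −78 °C; then 5, −78 °C; 1 M HCl
Reagents that add atoms: none
Why: Allylbarium addition to an aldehyde goes through the α-carbon, 1,2 on enals and with retention of the E-alkene, so the linear homoallylic alcohol forms; the new carbinol centre and the citral-derived alkene geometry are not controlled and are erased in step 5.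

**Step 5**
Reactants: 7 (2E)-1-{[tert-butyl(dimethyl)silyl]oxy}-3,7,11-trimethyldodeca-2,6,10-trien-5-ol
Product: 10 tert-butyl(dimethyl){[(4aR,8aS)-1,1,3,6-tetramethyl-1,4,4a,7,8,8a-hexahydronaphthalen-2-yl]methoxy}silane, via allyl cation 8 (not isolated), via bicyclic cation 9 (not isolated)
Conditions: chiral IDPi acid [imidodiphosphorimidate built from two 3,3'-bis(3,5-bis(trifluoromethyl)phenyl)-BINOL units with P=N–SO2CF3 groups, one antipode, 5 mol%], 5 Å molecular sieves, PhCF3/(CF3)2CHOH, −40 °C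
Reagents that add atoms: none
Why: Proposed new method: the confined chiral Brønsted acid ionises the allylic alcohol to a cisoid 1,1,3-trialkylallyl cation held as a contact ion pair with the chiral anion; the terminal prenyl alkene adds to C5 (ring A, the neryl-to-terpinyl closure) while the developing dimethylcarbinyl cation is taken up by the C2=C3 alkene (ring B, Markovnikov 6-endo), and loss of H-2 gives the tetrasubstituted alkene, so both ring-fusion centres are set in the first C–C bond formation inside the chiral pocket, the compact folded cation–olefin [4+2]-like array with sp2 atoms in the tether giving the cis fusion; closest known chemistry is the IDPi-catalysed asymmetric cyclisation of neral to isopiperitenol, IDPi-catalysed polyene cyclisations and the acid-mediated citral–olivetol route to cis-fused tetrahydrocannabinoids.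

**Step 6**
Reactants: 10 tert-butyl(dimethyl){[(4aR,8aS)-1,1,3,6-tetramethyl-1,4,4a,7,8,8a-hexahydronaphthalen-2-yl]methoxy}silane
Product: 11 {[(4aR,8aS)-1,1,3,6-tetramethyl-1,4,4a,7,8,8a-hexahydronaphthalen-2-yl]methyl}triphenylphosphonium bromide
Conditions: PPh3·HBr, MeOH, rt
Reagents that add atoms: triphenylphosphine hydrobromide, [Br-].c1ccc(cc1)[PH+](c1ccccc1)c1ccccc1
Why: The mild acid salt cleaves the allylic silyl ether and turns the allylic alcohol, by way of the allyl cation or bromide, into the primary phosphonium salt (allylic substitution at the less hindered terminus, as for cyclogeranyl and retinyl salts); the ring-fusion centres are not touched.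

**Step 7**
Reactants: 12 geraniol
Product: 13 [(2R,3R)-3-methyl-3-(4-methylpent-3-en-1-yl)oxiran-2-yl]methanol
Conditions: Ti(OiPr)4 (5 mol%), D-(−)-diethyl tartrate (6 mol%), t-BuOOH, 4 Å molecular sieves, CH2Cl2, −20 °C
Reagents that add atoms: tert-butyl hydroperoxide, CC(C)(C)OO
Why: Sharpless asymmetric epoxidation is hydroxyl-directed, so only the 2,3-alkene reacts, and the D-tartrate catalyst gives the (2R,3R) epoxide; its C3 is the carbon that becomes C6 of the dioxane after inversion.

**Step 8**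
Reactants: 13 [(2R,3R)-3-methyl-3-(4-methylpent-3-en-1-yl)oxiran-2-yl]methanol
Product: 14 triethyl{[(2R,3R)-3-methyl-3-(4-methylpent-3-en-1-yl)oxiran-2-yl]methoxy}silane
Conditions: TESCl, imidazole, CH2Cl2, 0 °C
Reagents that add atoms: chlorotriethylsilane, CC[Si](Cl)(CC)CC
Why: Silyl ether protection keeps the primary alcohol from being acylated in step 10, and the TES group is chosen because it falls off under the acid of step 11; no stereocentre is touched.

**Step 9**
Reactants: 14 triethyl{[(2R,3R)-3-methyl-3-(4-methylpent-3-en-1-yl)oxiran-2-yl]methoxy}silane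
Product: 16 3-[(2R,3R)-2-methyl-3-{[(triethylsilyl)oxy]methyl}oxiran-2-yl]propanal, via ozonide 15 (not isolated)
Conditions: O3, CH2Cl2, −78 °C; then Me2S, −78 °C to rt
Reagents that add atoms: ozone, [O-][O+]=O
Why: Ozonolysis with reductive work-up cleaves the only alkene to the aldehyde; the epoxide and silyl ether are inert, so both epoxide centres are kept.

**Step 10**
Reactants: 16 3-[(2R,3R)-2-methyl-3-{[(triethylsilyl)oxy]methyl}oxiran-2-yl]propanal; 17 propanoyl chloride
Product: 19 (3R,4S)-3-methyl-4-{2-[(2R,3R)-2-methyl-3-{[(triethylsilyl)oxy]methyl}oxiran-2-yl]ethyl}oxetan-2-one, via methylketene 18 (not isolated)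
Conditions: O-trimethylsilylquinine (10 mol%), LiClO4, i-Pr2NEt, CH2Cl2/Et2O, −78 °C
Reagents that add atoms: none
Why: Catalytic asymmetric ketene–aldehyde [2+2] cycloaddition (acyl halide–aldehyde cyclocondensation): the alkaloid turns methylketene into a Z-ammonium enolate that adds to the LiClO4-activated aldehyde through a closed transition state, giving the cis β-lactone with catalyst-controlled (3R,4S) configuration, independent of the remote epoxide.

**Step 11**
Reactants: 19 (3R,4S)-3-methyl-4-{2-[(2R,3R)-2-methyl-3-{[(triethylsilyl)oxy]methyl}oxiran-2-yl]ethyl}oxetan-2-one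
Product: 21 (2R)-2-[(3R,6S)-6-[(1R)-1,2-dihydroxyethyl]-6-methyl-1,2-dioxan-3-yl]propanoic acid, via hydroperoxide 20 (not isolated)
Conditions: anhydrous H2O2 in Et2O, H3PMo12O40 (3 mol%), 0 °C to rt; aqueous work-up
Reagents that add atoms: hydrogen peroxide, OO
Why: Proposed new method: acid-catalysed perhydrolysis of the trisubstituted epoxide at its tertiary carbon (anti opening, inversion) is known; the tertiary hydroperoxide then opens the β-lactone by 6-exo SN2 attack at the alkyl C–O carbon (inversion), the mode in which β-lactones react with neutral oxygen nucleophiles under acid and the lactone counterpart of the known acid-promoted hydroperoxide–oxetane closure to 1,2-dioxanes, so C6 and C3 of the dioxane are set by two inversions, C2 of the acid is carried over from the lactone, the carboxylic acid is freed and the TES ether is lost.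

**Step 12**
Reactants: 21 (2R)-2-[(3R,6S)-6-[(1R)-1,2-dihydroxyethyl]-6-methyl-1,2-dioxan-3-yl]propanoic acid
Product: 22 (2R)-2-[(3R,6S)-6-formyl-6-methyl-1,2-dioxan-3-yl]propanoic acid
Conditions: NaIO4, THF/H2O, 0 °C
Reagents that add atoms: none
Why: Periodate glycol cleavage removes the terminal carbon as formaldehyde and leaves an aldehyde on the quaternary peroxide carbon, which has no α-hydrogen and cannot epimerise; the O–O bond and the acid are inert to periodate.

**Step 13**
Reactants: 11 {[(4aR,8aS)-1,1,3,6-tetramethyl-1,4,4a,7,8,8a-hexahydronaphthalen-2-yl]methyl}triphenylphosphonium bromide; 22 (2R)-2-[(3R,6S)-6-formyl-6-methyl-1,2-dioxan-3-yl]propanoic acid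
Product: 24 (2R)-2-[(3R,6S)-6-methyl-6-{2-[(4aR,8aS)-1,1,3,6-tetramethyl-1,4,4a,7,8,8a-hexahydronaphthalen-2-yl]ethenyl}-1,2-dioxan-3-yl]propanoic acid (E/Z mixture), via ylide 23 (not isolated)
Conditions: KN(SiMe3)2 (2.1 equiv), THF, −78 to 0 °C; dilute HCl work-up
Reagents that add atoms: none
Why: Wittig olefination of the semi-stabilised allylic ylide with the non-enolisable aldehyde; the acid reacts as its potassium carboxylate, which suppresses α-deprotonation and hence retro-oxa-Michael opening or epimerisation at C2, and the alkene geometry does not matter because the bond is reduced next.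

**Step 14**
Reactants: 24 (2R)-2-[(3R,6S)-6-methyl-6-{2-[(4aR,8aS)-1,1,3,6-tetramethyl-1,4,4a,7,8,8a-hexahydronaphthalen-2-yl]ethenyl}-1,2-dioxan-3-yl]propanoic acid
Product: 25 (2R)-2-[(3R,6R)-6-methyl-6-{2-[(4aR,8aS)-1,1,3,6-tetramethyl-1,4,4a,7,8,8a-hexahydronaphthalen-2-yl]ethyl}-1,2-dioxan-3-yl]propanoic acid
Conditions: 2-nitrobenzenesulfonylhydrazide, Et3N, CH2Cl2, rt
Reagents that add atoms: none
Why: Diimide reduction transfers H2 in a concerted syn fashion fastest to the disubstituted alkene, very slowly to the tri- and tetrasubstituted ring alkenes and not at all to the O–O bond, so only the linker is saturated and all five stereocentres are unchanged (the C6 descriptor changes from S to R only through the priority switch).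

**Compound list**
1 | 3-methylbut-2-en-1-ol (prenol) | CC(C)=CCO | starting material
2 | tert-butyl(dimethyl)[(3-methylbut-2-en-1-yl)oxy]silane | CC(C)=CCO[Si](C)(C)C(C)(C)C | intermediate
3 | (2E)-4-{[tert-butyl(dimethyl)silyl]oxy}-2-methylbut-2-en-1-ol | OC/C(C)=C/CO[Si](C)(C)C(C)(C)C | intermediate
4 | tert-butyl{[(2E)-4-chloro-3-methylbut-2-en-1-yl]oxy}dimethylsilane | ClC/C(C)=C/CO[Si](C)(C)C(C)(C)C | intermediate
5 | citral (3,7-dimethylocta-2,6-dienal, E/Z mixture) | CC(C)=CCCC(C)=CC=O | starting material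
6 | [(2E)-4-{[tert-butyl(dimethyl)silyl]oxy}-2-methylbut-2-en-1-yl]barium chloride | Cl[Ba]C/C(C)=C/CO[Si](C)(C)C(C)(C)C | intermediate
7 | (2E)-1-{[tert-butyl(dimethyl)silyl]oxy}-3,7,11-trimethyldodeca-2,6,10-trien-5-ol (6E/6Z mixture, racemic) | CC(C)=CCCC(C)=CC(O)C/C(C)=C/CO[Si](C)(C)C(C)(C)C | intermediate
8 | cisoid allyl cation of 7 (charge over C5–C7, ion pair with the catalyst anion) | CC(C)=CCC/C(C)=C\[CH+]C/C(C)=C/CO[Si](C)(C)C(C)(C)C | intermediate
9 | (4aR,8aS)-2-({[tert-butyl(dimethyl)silyl]oxy}methyl)-1,1,3,6-tetramethyl-1,2,3,4,4a,7,8,8a-octahydronaphthalen-3-ylium (C2 unspecified) | CC1=C[C@H]2C[C+](C)C(CO[Si](C)(C)C(C)(C)C)C(C)(C)[C@H]2CC1 | intermediate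
10 | tert-butyl(dimethyl){[(4aR,8aS)-1,1,3,6-tetramethyl-1,4,4a,7,8,8a-hexahydronaphthalen-2-yl]methoxy}silane | CC1=C[C@H]2CC(C)=C(CO[Si](C)(C)C(C)(C)C)C(C)(C)[C@H]2CC1 | intermediate
11 | {[(4aR,8aS)-1,1,3,6-tetramethyl-1,4,4a,7,8,8a-hexahydronaphthalen-2-yl]methyl}triphenylphosphonium bromide | CC1=C[C@H]2CC(C)=C(C[P+](c3ccccc3)(c3ccccc3)c3ccccc3)C(C)(C)[C@H]2CC1.[Br-] | intermediate
12 | geraniol | CC(C)=CCC/C(C)=C/CO | starting material
13 | [(2R,3R)-3-methyl-3-(4-methylpent-3-en-1-yl)oxiran-2-yl]methanol | OC[C@H]1O[C@]1(C)CCC=C(C)C | intermediate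
14 | triethyl{[(2R,3R)-3-methyl-3-(4-methylpent-3-en-1-yl)oxiran-2-yl]methoxy}silane | CC[Si](CC)(CC)OC[C@H]1O[C@]1(C)CCC=C(C)C | intermediate
15 | 3,3-dimethyl-5-{2-[(2R,3R)-2-methyl-3-{[(triethylsilyl)oxy]methyl}oxiran-2-yl]ethyl}-1,2,4-trioxolane (ozonide, C5 unspecified) | CC[Si](CC)(CC)OC[C@H]1O[C@]1(C)CCC1OOC(C)(C)O1 | intermediate
16 | 3-[(2R,3R)-2-methyl-3-{[(triethylsilyl)oxy]methyl}oxiran-2-yl]propanal | CC[Si](CC)(CC)OC[C@H]1O[C@]1(C)CCC=O | intermediate
17 | propanoyl chloride | CCC(Cl)=O | starting material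
18 | methylketene | CC=C=O | intermediate
19 | (3R,4S)-3-methyl-4-{2-[(2R,3R)-2-methyl-3-{[(triethylsilyl)oxy]methyl}oxiran-2-yl]ethyl}oxetan-2-one | C[C@H]1C(=O)O[C@H]1CC[C@@]2(C)O[C@@H]2CO[Si](CC)(CC)CC | intermediate
20 | (3R,4S)-4-{(3S,4R)-3-hydroperoxy-4-hydroxy-3-methyl-5-[(triethylsilyl)oxy]pentyl}-3-methyloxetan-2-one | C[C@H]1C(=O)O[C@H]1CC[C@](C)(OO)[C@H](O)CO[Si](CC)(CC)CC | intermediate
21 | (2R)-2-[(3R,6S)-6-[(1R)-1,2-dihydroxyethyl]-6-methyl-1,2-dioxan-3-yl]propanoic acid | OC[C@@H](O)[C@]1(C)CC[C@H]([C@@H](C)C(=O)O)OO1 | intermediate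
22 | (2R)-2-[(3R,6S)-6-formyl-6-methyl-1,2-dioxan-3-yl]propanoic acid | O=C[C@]1(C)CC[C@H]([C@@H](C)C(=O)O)OO1 | intermediate
23 | {[(4aR,8aS)-1,1,3,6-tetramethyl-1,4,4a,7,8,8a-hexahydronaphthalen-2-yl]methylidene}triphenylphosphorane | CC1=C[C@H]2CC(C)=C(C=P(c3ccccc3)(c3ccccc3)c3ccccc3)C(C)(C)[C@H]2CC1 | intermediate
24 | (2R)-2-[(3R,6S)-6-methyl-6-{2-[(4aR,8aS)-1,1,3,6-tetramethyl-1,4,4a,7,8,8a-hexahydronaphthalen-2-yl]ethenyl}-1,2-dioxan-3-yl]propanoic acid (E/Z mixture) | CC1=C[C@H]2CC(C)=C(C=C[C@]3(C)CC[C@H]([C@@H](C)C(=O)O)OO3)C(C)(C)[C@H]2CC1 | intermediate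
25 | (2R)-2-[(3R,6R)-6-methyl-6-{2-[(4aR,8aS)-1,1,3,6-tetramethyl-1,4,4a,7,8,8a-hexahydronaphthalen-2-yl]ethyl}-1,2-dioxan-3-yl]propanoic acid | CC1=C[C@H]2CC(C)=C(CC[C@]3(C)CC[C@H]([C@@H](C)C(=O)O)OO3)C(C)(C)[C@H]2CC1 | target

**Totals**
Total step count: 14. Longest linear sequence: 8 steps (steps 1–6, 13, 14, or steps 7–12, 13, 14).

**Steps most likely to fail, with fallbacks**

Step 5 (bicyclisation) is the main risk: the trans-fused isomer, double-bond isomers or low enantiomeric excess may result. The fallback builds the two rings one after the other under auxiliary control; it sets out from 4 and comes back at 10. 2-Methylbut-1-en-3-yne is hydroborated with pinacolborane (Cp2Zr(H)Cl cat.) to the (E)-dienyl pinacol boronate F1. Suzuki allylation of 4 with F1 (Pd(PPh3)4, zerovalent palladium, K3PO4) gives the silyloxy triene F2. A Diels–Alder reaction of F2 with (R)-3-acryloyl-4-benzyl-1,3-oxazolidin-2-one (Et2AlCl, −78 °C) builds ring A endo, with the two centres cis and the face set by the auxiliary, giving the imide adduct F3. Excess MeMgBr converts it into the tertiary alcohol F4 with release of the auxiliary. Catalytic HNTf2 in CH2Cl2 at −78 °C ionises F4 and the side-chain alkene closes ring B, which gives 10.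

Step 11 (peroxide double ring opening) may fail if the hydroxyl freed from the epoxide, or external H2O2, opens the lactone before the tertiary hydroperoxide does. The fallback reverses the roles of the two electrophiles; it sets out from 19 and comes back at 21. Neutral anhydrous H2O2 without acid opens only the β-lactone at its alkyl carbon (inversion) to give the β-hydroperoxy acid F5. Catalytic camphorsulfonic acid then lets this secondary hydroperoxide open the epoxide 6-exo at its tertiary carbon (inversion, the established hydroperoxide–epoxide closure) and removes the TES group, which gives 21.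

Step 13 (Wittig union) joins a hindered ylide to a neopentyl-type aldehyde and may be slow. The fallback replaces the phosphorus ylide by a smaller sulfone carbanion; it sets out from 10 and comes back at 24. Bu4NF gives the allylic alcohol F6. A Mitsunobu reaction with 1-phenyl-1H-tetrazole-5-thiol (PPh3, diisopropyl azodicarboxylate) gives the tetrazolyl sulfide F7. Oxidation with (NH4)6Mo7O24/H2O2 gives the tetrazolyl sulfone F8. Julia–Kocienski olefination of 22 (as its potassium salt) with F8 and KN(SiMe3)2 at −78 °C gives 24.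

**Further compounds**
F1 | step 5 | 4,4,5,5-tetramethyl-2-[(1E)-3-methylbuta-1,3-dien-1-yl]-1,3,2-dioxaborolane | CC(=C)/C=C/B1OC(C)(C)C(C)(C)O1
F2 | step 5 | tert-butyl{[(2E,5E)-3,7-dimethylocta-2,5,7-trien-1-yl]oxy}dimethylsilane | C=C(C)/C=C/C/C(C)=C/CO[Si](C)(C)C(C)(C)C
F3 | step 5 | (4R)-4-benzyl-3-({(1S,2R)-2-[(2E)-4-{[tert-butyl(dimethyl)silyl]oxy}-2-methylbut-2-en-1-yl]-4-methylcyclohex-3-en-1-yl}carbonyl)-1,3-oxazolidin-2-one | CC1=C[C@@H](C/C(C)=C/CO[Si](C)(C)C(C)(C)C)[C@@H](C(=O)N2C(=O)OC[C@H]2Cc2ccccc2)CC1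
F4 | step 5 | 2-{(1S,2R)-2-[(2E)-4-{[tert-butyl(dimethyl)silyl]oxy}-2-methylbut-2-en-1-yl]-4-methylcyclohex-3-en-1-yl}propan-2-ol | CC1=C[C@@H](C/C(C)=C/CO[Si](C)(C)C(C)(C)C)[C@@H](C(C)(C)O)CC1
F5 | step 11 | (2R,3R)-3-hydroperoxy-2-methyl-5-[(2R,3R)-2-methyl-3-{[(triethylsilyl)oxy]methyl}oxiran-2-yl]pentanoic acid | C[C@@H](C(=O)O)[C@H](OO)CC[C@@]1(C)O[C@@H]1CO[Si](CC)(CC)CC
F6 | step 13 | [(4aR,8aS)-1,1,3,6-tetramethyl-1,4,4a,7,8,8a-hexahydronaphthalen-2-yl]methanol | CC1=C[C@H]2CC(C)=C(CO)C(C)(C)[C@H]2CC1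
F7 | step 13 | 1-phenyl-5-({[(4aR,8aS)-1,1,3,6-tetramethyl-1,4,4a,7,8,8a-hexahydronaphthalen-2-yl]methyl}sulfanyl)-1H-tetrazole | CC1=C[C@H]2CC(C)=C(CSc3nnnn3-c3ccccc3)C(C)(C)[C@H]2CC1
F8 | step 13 | 1-phenyl-5-({[(4aR,8aS)-1,1,3,6-tetramethyl-1,4,4a,7,8,8a-hexahydronaphthalen-2-yl]methyl}sulfonyl)-1H-tetrazole | CC1=C[C@H]2CC(C)=C(CS(=O)(=O)c3nnnn3-c3ccccc3)C(C)(C)[C@H]2CC1
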